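**Plan**
- **Cuts:** the three MOM ethers come off last. Ring C is opened at O1–C2 and C2–C3, where C2 is one carbon from a formamide acetal. The 2-hydroxyaryl benzyl ketone left over is cut at O1–C8a and C4–C4a together, giving a ring A aryne and the ring B chromenylacetic acid.
- **Enabling feature:** O1 and the C4 carbonyl sit on the neighbouring ring A carbons C8a and C4a, and the C5 oxygen lies directly beside C4a. A 3-alkoxyaryne leaves this contiguous O / acyl / O pattern when it takes up the oxygen and the acyl half of a carboxylic acid.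
- **Forward:** phloroglucinol is prenylated at the future C6 between two MOM ethers and converted into an ortho-silylaryl triflate. The dimethylpyran ring on ring B comes from a propargyl Claisen cascade on 3,4-dihydroxybenzaldehyde, and the aldehyde is homologated to the acid. The fragments are joined in step 13, and ring C closes in step 14.
- **Stereochemistry:** the target has no stereocentre. The prenyl alkene ends in two methyl groups and the pyran alkene is ring-locked, so nothing needs control.

Key step: step 13

Remark: isoflavone numbering (O1, C2, C3, C4, C4a, C5 to C8, C8a) is used for ring A throughout. The alkene geometry of the two transient enamide-type intermediates (steps 11 and 14) does not affect the outcome and is left open in their SMILES.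

Step 1
Reactants: 1 phloroglucinol (benzene-1,3,5-triol)
Product: 2 3,5-bis(methoxymethoxy)phenol
Conditions: MOMCl (2.0 equiv), i-Pr2NEt, DMF, 0 °C to rt
Reagents that add atoms: chloromethyl methyl ether, COCCl
Why: Williamson-type O-alkylation of a phenol with a chloromethyl ether, in which two equivalents cap the three equivalent hydroxyls statistically and the mono- and tris-ethers of this cheap starting material are removed by chromatography and recycled.

Step 2
Reactants: 2 3,5-bis(methoxymethoxy)phenol
Product: 3 [3,5-bis(methoxymethoxy)phenoxy]tri(propan-2-yl)silane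
Conditions: TIPSCl, imidazole, DMF, rt
Reagents that add atoms: chlorotri(propan-2-yl)silane, CC(C)[Si](Cl)(C(C)C)C(C)C
Why: Standard imidazole-promoted silylation of the one remaining phenol, with the bulky and poorly coordinating TIPS ether chosen because it closes off its two ortho positions in the next step.

Step 3
Reactants: 3 [3,5-bis(methoxymethoxy)phenoxy]tri(propan-2-yl)silane, 4 prenyl bromide (1-bromo-3-methylbut-2-ene)
Product: 6 [3,5-bis(methoxymethoxy)-4-(3-methylbut-2-en-1-yl)phenoxy]tri(propan-2-yl)silane, via aryllithium 5 (not isolated)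
Conditions: n-BuLi, TMEDA, THF, 0 °C; then 4, −78 °C to rt
Reagents that add atoms: none
Why: Directed ortho-metalation, in which the two MOM ethers together place lithium on the carbon between them while the carbons beside OTIPS are shielded, followed by SN2 alkylation of the aryllithium with the primary allylic bromide, a common way to 2-prenylresorcinol ethers.

Step 4
Reactants: 6 [3,5-bis(methoxymethoxy)-4-(3-methylbut-2-en-1-yl)phenoxy]tri(propan-2-yl)silane
Product: 7 3,5-bis(methoxymethoxy)-4-(3-methylbut-2-en-1-yl)phenol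
Conditions: Bu4NF, THF, 0 °C
Reagents that add atoms: none
Why: Fluoride-induced cleavage of an aryl silyl ether, driven by the strong Si–F bond, which leaves the MOM acetals and the alkene untouched.

Step 5
Reactants: 7 3,5-bis(methoxymethoxy)-4-(3-methylbut-2-en-1-yl)phenol
Product: 8 3,5-bis(methoxymethoxy)-4-(3-methylbut-2-en-1-yl)phenyl N-(propan-2-yl)carbamate
Conditions: i-PrNCO, Et3N (cat.), CH2Cl2, rt
Reagents that add atoms: isopropyl isocyanate, CC(C)N=C=O
Why: Base-catalysed addition of a phenol to an isocyanate installs a secondary O-aryl carbamate, a strong oxygen-based directing group that can later be removed under mild basic conditions.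

Step 6
Reactants: 8 3,5-bis(methoxymethoxy)-4-(3-methylbut-2-en-1-yl)phenyl N-(propan-2-yl)carbamate
Product: 12 3,5-bis(methoxymethoxy)-4-(3-methylbut-2-en-1-yl)-2-(trimethylsilyl)phenyl N-(propan-2-yl)carbamate, via N-silyl carbamate 9 (not isolated), via ortho-lithiated carbamate 10 (not isolated), via C-silylated N-silyl carbamate 11 (not isolated)
Conditions: TBSOTf, TMEDA, Et2O, 0 °C to rt; n-BuLi, TMEDA, −78 °C; TMSCl, −78 °C to rt; cold aq. NaHSO4 work-up
Reagents that add atoms: chlorotrimethylsilane, C[Si](C)(C)Cl
Why: Directed ortho-metalation of an in situ N-silylated O-aryl N-isopropylcarbamate (the N-silyl group masks the N–H and prevents loss of isocyanate), in which the two free ring carbons are equivalent by symmetry and each lies between the carbamate and a MOM ether, so kinetic lithiation at −78 °C should outrun deprotonation of the prenyl CH2, and the labile N–Si bond is hydrolysed on work-up.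

Step 7
Reactants: 12 3,5-bis(methoxymethoxy)-4-(3-methylbut-2-en-1-yl)-2-(trimethylsilyl)phenyl N-(propan-2-yl)carbamate
Product: 14 3,5-bis(methoxymethoxy)-4-(3-methylbut-2-en-1-yl)-2-(trimethylsilyl)phenyl trifluoromethanesulfonate, via silylphenol 13 (not isolated)
Conditions: Et2NH, DBU, MeCN, 40 °C; then PhNTf2, rt
Reagents that add atoms: N-phenylbis(trifluoromethanesulfonimide), O=S(=O)(N(c1ccccc1)S(=O)(=O)C(F)(F)F)C(F)(F)F
Why: E1cB cleavage of the secondary carbamate (DBU removes the N–H, and the expelled isocyanate is scavenged by diethylamine) followed by triflation of the phenoxide in the same flask with a mild triflyl donor, the established entry to ortho-silylaryl triflates.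

Step 8
Reactants: 15 3,4-dihydroxybenzaldehyde, 16 3-chloro-3-methylbut-1-yne
Product: 17 3-hydroxy-4-[(2-methylbut-3-yn-2-yl)oxy]benzaldehyde
Conditions: K2CO3 (1.05 equiv), KI (cat.), CuI (cat.), DMF, 60 °C
Reagents that add atoms: none
Why: Copper-assisted etherification of a phenoxide with a tertiary propargylic chloride, in which one equivalent of carbonate ionises only the 4-OH (far more acidic because it is para to the formyl group), the same basis as the known 4-O-selective alkylations of this aldehyde.

Step 9
Reactants: 17 3-hydroxy-4-[(2-methylbut-3-yn-2-yl)oxy]benzaldehyde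
Product: 18 3-(methoxymethoxy)-4-[(2-methylbut-3-yn-2-yl)oxy]benzaldehyde
Conditions: MOMCl, i-Pr2NEt, CH2Cl2, 0 °C to rt
Reagents that add atoms: chloromethyl methyl ether, COCCl
Why: Routine MOM etherification of the single free phenol, giving ring B the same acid-labile protecting group as ring A so that one final operation unmasks all three phenols.

Step 10
Reactants: 18 3-(methoxymethoxy)-4-[(2-methylbut-3-yn-2-yl)oxy]benzaldehyde
Product: 20 8-(methoxymethoxy)-2,2-dimethyl-2H-chromene-6-carbaldehyde, via allenylphenol 19 (not isolated)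
Conditions: 1,2-dichlorobenzene, 180 °C
Reagents that add atoms: none
Why: Aromatic propargyl Claisen rearrangement to the only free ortho carbon, tautomerisation to the allenylphenol, 1,5-hydrogen shift and oxa-6π electrocyclisation build the 2,2-dimethyl-2H-pyran ring, the standard thermal chromene synthesis.

Step 11
Reactants: 20 8-(methoxymethoxy)-2,2-dimethyl-2H-chromene-6-carbaldehyde
Product: 22 2-[8-(methoxymethoxy)-2,2-dimethyl-2H-chromen-6-yl]acetonitrile, via tosylvinyl formamide 21 (not isolated)
Conditions: TosMIC, KOt-Bu, DME, −40 °C; then MeOH, reflux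
Reagents that add atoms: p-toluenesulfonylmethyl isocyanide, Cc1ccc(cc1)S(=O)(=O)C[N+]#[C-]
Why: Van Leusen reductive cyanation, in which the TosMIC anion adds to the aldehyde, the oxazoline opens to the N-(1-tosylvinyl)formamide, and methanolysis of the formyl group with loss of sulfinate leaves the one-carbon-longer nitrile under basic conditions that spare acetal and chromene.

Step 12
Reactants: 22 2-[8-(methoxymethoxy)-2,2-dimethyl-2H-chromen-6-yl]acetonitrile
Product: 23 2-[8-(methoxymethoxy)-2,2-dimethyl-2H-chromen-6-yl]acetic acid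
Conditions: KOH, EtOH–H2O, reflux; then cold 1 M HCl to pH 3–4
Reagents that add atoms: water, O; potassium hydroxide, [K+].[OH-]
Why: Alkaline hydrolysis of an arylacetonitrile through the primary amide, which the MOM ether and the chromene tolerate, with brief cold acidification to free the acid without touching the acetal.

Step 13
Reactants: 14 3,5-bis(methoxymethoxy)-4-(3-methylbut-2-en-1-yl)-2-(trimethylsilyl)phenyl trifluoromethanesulfonate, 23 2-[8-(methoxymethoxy)-2,2-dimethyl-2H-chromen-6-yl]acetic acid
Product: 26 1-[6-hydroxy-2,4-bis(methoxymethoxy)-3-(3-methylbut-2-en-1-yl)phenyl]-2-[8-(methoxymethoxy)-2,2-dimethyl-2H-chromen-6-yl]ethan-1-one, via aryne 24 (not isolated), via ortho-metalated aryl ester 25 (not isolated)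
Conditions: CsF (4 equiv), THF, 125 °C, sealed tube (14 in 1.5-fold excess)
Reagents that add atoms: none
Why: Fluoride strips the trimethylsilyl group of 14 and triflate leaves, so aryne 24 (triple bond between C4a and C8a) is fed slowly into the cesium carboxylate of 23; the carboxylate oxygen adds to C8a, and the aryl anion 25 that appears at C4a attacks the adjacent ester carbonyl through a strained four-membered alkoxide, which opens to the chelated ortho-acyl phenoxide (an anionic Fries-type 1,3-shift of the acyl group from O to C). The closest known reaction is of this same type, the CsF-induced insertion of arynes from ortho-silylaryl triflates into the C–O bond of aliphatic and aromatic carboxylic acids to give ortho-hydroxyaryl ketones, which is regioselective for 3-methoxybenzyne. No ring persists from the step and no stereocentre is created, but O1–C8a and C4–C4a are both formed. The required regioselectivity (oxygen to C8a, acyl to C4a) is secured by the C5 OMOM group beside the triple bond, whose inductive pull distorts the aryne so that the remote carbon C8a is the more electrophilic terminus and the charge builds up on C4a next to the oxygen. The required chemoselectivity is acyl transfer ahead of protonation of 25, which the ethereal solvent, the high temperature and the excess CsF (holding the acid as its salt) all favour. The prenyl group is para to C8a and cannot reach the triple bond, and carboxylate addition should outrun intermolecular ene or [2+2] capture by the two alkenes.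

Step 14
Reactants: 26 1-[6-hydroxy-2,4-bis(methoxymethoxy)-3-(3-methylbut-2-en-1-yl)phenyl]-2-[8-(methoxymethoxy)-2,2-dimethyl-2H-chromen-6-yl]ethan-1-one
Product: 28 5,7-bis(methoxymethoxy)-3-[8-(methoxymethoxy)-2,2-dimethyl-2H-chromen-6-yl]-6-(3-methylbut-2-en-1-yl)-4H-chromen-4-one, via enaminone 27 (not isolated)
Conditions: Me2NCH(OMe)2, toluene, 90 °C
Reagents that add atoms: N,N-dimethylformamide dimethyl acetal, COC(OC)N(C)C
Why: Condensation of the doubly activated methylene with the formamide acetal gives the enaminone (C2–C3), whose free phenol then displaces dimethylamine by addition–elimination and closes ring C (O1–C2), the standard deoxybenzoin route to isoflavones.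

Step 15
Reactants: 28 5,7-bis(methoxymethoxy)-3-[8-(methoxymethoxy)-2,2-dimethyl-2H-chromen-6-yl]-6-(3-methylbut-2-en-1-yl)-4H-chromen-4-one
Product: 29 gancaonin H, 5,7-dihydroxy-3-(8-hydroxy-2,2-dimethyl-2H-chromen-6-yl)-6-(3-methylbut-2-en-1-yl)-4H-chromen-4-one
Conditions: dilute HCl in MeOH, 40 °C
Reagents that add atoms: none
Why: Acid-catalysed acetal exchange with methanol removes all three MOM groups, and dilute acid at moderate temperature is the usual way to unmask prenylated isoflavones without cyclising the prenyl group onto a neighbouring phenol or adding solvent to the chromene.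

**Compound list**
1 | phloroglucinol | Oc1cc(O)cc(O)c1 | starting material
2 | 3,5-bis(methoxymethoxy)phenol | COCOc1cc(O)cc(OCOC)c1 | intermediate
3 | [3,5-bis(methoxymethoxy)phenoxy]tri(propan-2-yl)silane | COCOc1cc(O[Si](C(C)C)(C(C)C)C(C)C)cc(OCOC)c1 | intermediate
4 | prenyl bromide | CC(C)=CCBr | starting material
5 | 2,6-bis(methoxymethoxy)-4-[tri(propan-2-yl)silyloxy]phenyllithium | [Li]c1c(OCOC)cc(O[Si](C(C)C)(C(C)C)C(C)C)cc1OCOC | intermediate
6 | [3,5-bis(methoxymethoxy)-4-(3-methylbut-2-en-1-yl)phenoxy]tri(propan-2-yl)silane | CC(C)=CCc1c(OCOC)cc(O[Si](C(C)C)(C(C)C)C(C)C)cc1OCOC | intermediate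
7 | 3,5-bis(methoxymethoxy)-4-(3-methylbut-2-en-1-yl)phenol | CC(C)=CCc1c(OCOC)cc(O)cc1OCOC | intermediate
8 | 3,5-bis(methoxymethoxy)-4-(3-methylbut-2-en-1-yl)phenyl N-(propan-2-yl)carbamate | CC(C)=CCc1c(OCOC)cc(OC(=O)NC(C)C)cc1OCOC | intermediate
9 | 3,5-bis(methoxymethoxy)-4-(3-methylbut-2-en-1-yl)phenyl N-(tert-butyldimethylsilyl)-N-(propan-2-yl)carbamate | CC(C)=CCc1c(OCOC)cc(OC(=O)N(C(C)C)[Si](C)(C)C(C)(C)C)cc1OCOC | intermediate
10 | 2-lithio derivative of 9 | CC(C)=CCc1c(OCOC)cc(OC(=O)N(C(C)C)[Si](C)(C)C(C)(C)C)c([Li])c1OCOC | intermediate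
11 | 2-(trimethylsilyl) derivative of 9 | CC(C)=CCc1c(OCOC)cc(OC(=O)N(C(C)C)[Si](C)(C)C(C)(C)C)c([Si](C)(C)C)c1OCOC | intermediate
12 | 3,5-bis(methoxymethoxy)-4-(3-methylbut-2-en-1-yl)-2-(trimethylsilyl)phenyl N-(propan-2-yl)carbamate | CC(C)=CCc1c(OCOC)cc(OC(=O)NC(C)C)c([Si](C)(C)C)c1OCOC | intermediate
13 | 3,5-bis(methoxymethoxy)-4-(3-methylbut-2-en-1-yl)-2-(trimethylsilyl)phenol | CC(C)=CCc1c(OCOC)cc(O)c([Si](C)(C)C)c1OCOC | intermediate
14 | 3,5-bis(methoxymethoxy)-4-(3-methylbut-2-en-1-yl)-2-(trimethylsilyl)phenyl trifluoromethanesulfonate | CC(C)=CCc1c(OCOC)cc(OS(=O)(=O)C(F)(F)F)c([Si](C)(C)C)c1OCOC | intermediate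
15 | 3,4-dihydroxybenzaldehyde | O=Cc1ccc(O)c(O)c1 | starting material
16 | 3-chloro-3-methylbut-1-yne | CC(C)(Cl)C#C | starting material
17 | 3-hydroxy-4-[(2-methylbut-3-yn-2-yl)oxy]benzaldehyde | O=Cc1ccc(OC(C)(C)C#C)c(O)c1 | intermediate
18 | 3-(methoxymethoxy)-4-[(2-methylbut-3-yn-2-yl)oxy]benzaldehyde | O=Cc1ccc(OC(C)(C)C#C)c(OCOC)c1 | intermediate
19 | 4-hydroxy-3-(methoxymethoxy)-5-(3-methylbuta-1,2-dien-1-yl)benzaldehyde | O=Cc1cc(C=C=C(C)C)c(O)c(OCOC)c1 | intermediate
20 | 8-(methoxymethoxy)-2,2-dimethyl-2H-chromene-6-carbaldehyde | O=Cc1cc(OCOC)c2OC(C)(C)C=Cc2c1 | intermediate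
21 | N-{2-[8-(methoxymethoxy)-2,2-dimethyl-2H-chromen-6-yl]-1-(4-methylbenzenesulfonyl)ethenyl}formamide | O=CNC(=Cc1cc(OCOC)c2OC(C)(C)C=Cc2c1)S(=O)(=O)c1ccc(C)cc1 | intermediate
22 | 2-[8-(methoxymethoxy)-2,2-dimethyl-2H-chromen-6-yl]acetonitrile | N#CCc1cc(OCOC)c2OC(C)(C)C=Cc2c1 | intermediate
23 | 2-[8-(methoxymethoxy)-2,2-dimethyl-2H-chromen-6-yl]acetic acid | OC(=O)Cc1cc(OCOC)c2OC(C)(C)C=Cc2c1 | intermediate
24 | 3,5-bis(methoxymethoxy)-4-(3-methylbut-2-en-1-yl)-1,2-didehydrobenzene (ring A aryne) | CC(C)=CCC1=C(OCOC)C#CC=C1OCOC | intermediate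
25 | 2-cesio-3,5-bis(methoxymethoxy)-4-(3-methylbut-2-en-1-yl)phenyl 2-[8-(methoxymethoxy)-2,2-dimethyl-2H-chromen-6-yl]acetate | CC(C)=CCc1c(OCOC)cc(OC(=O)Cc2cc(OCOC)c3OC(C)(C)C=Cc3c2)c([Cs])c1OCOC | intermediate
26 | 1-[6-hydroxy-2,4-bis(methoxymethoxy)-3-(3-methylbut-2-en-1-yl)phenyl]-2-[8-(methoxymethoxy)-2,2-dimethyl-2H-chromen-6-yl]ethan-1-one | CC(C)=CCc1c(OCOC)cc(O)c(C(=O)Cc2cc(OCOC)c3OC(C)(C)C=Cc3c2)c1OCOC | intermediate
27 | 3-(dimethylamino)-1-[6-hydroxy-2,4-bis(methoxymethoxy)-3-(3-methylbut-2-en-1-yl)phenyl]-2-[8-(methoxymethoxy)-2,2-dimethyl-2H-chromen-6-yl]prop-2-en-1-one | CC(C)=CCc1c(OCOC)cc(O)c(C(=O)C(=CN(C)C)c2cc(OCOC)c3OC(C)(C)C=Cc3c2)c1OCOC | intermediate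
28 | 5,7-bis(methoxymethoxy)-3-[8-(methoxymethoxy)-2,2-dimethyl-2H-chromen-6-yl]-6-(3-methylbut-2-en-1-yl)-4H-chromen-4-one | CC(C)=CCc1c(OCOC)cc2occ(-c3cc(OCOC)c4c(c3)C=CC(C)(C)O4)c(=O)c2c1OCOC | intermediate
29 | gancaonin H | CC(C)=CCc1c(O)cc2occ(-c3cc(O)c4c(c3)C=CC(C)(C)O4)c(=O)c2c1O | target

**Step count**
- Total steps: 15.
- Longest linear sequence: 10 steps (steps 1 to 7, then 13, 14 and 15).
- The ring B branch (steps 8 to 12) is five steps and converges at step 13.

**Steps most likely to fail**

**1. Step 13 (aryne insertion).**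
- The aryl anion may be protonated before the acyl group has migrated, which amounts to plain O-arylation of the acid.
- Surplus aryne may arylate the product phenoxide or its enolate.
- The electron-rich alkenes may capture the aryne.

The fallback sets out from acid 23 and carbamate 8 and comes back to the route at ketone 26. Acid 23 is coupled with MeNH(OMe)·HCl (EDC·HCl, N-methylmorpholine, CH2Cl2) to give the Weinreb amide N-methoxy-N-methyl-2-[8-(methoxymethoxy)-2,2-dimethyl-2H-chromen-6-yl]acetamide F1. Carbamate 8 is N-silylated and lithiated as in step 6 (9, then 10); this lithiation is already proven once 14 is in hand. Lithio compound 10 is acylated with F1 at −78 °C in a Weinreb ketone synthesis to give the N-silyl keto carbamate F2. The cold acidic work-up hydrolyses the N–Si bond and gives the keto carbamate F3. Treatment with Et2NH and DBU in MeCN, as in step 7, removes the carbamate and gives 26. In this variant C4–C4a is made by polar acylation of an aryl anion, and O1 is carried in from the phenol rather than from the acid.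

**2. Step 6 (ortho-silylation).**
- The doubly activated prenyl methylene may be deprotonated in competition with the ring carbon.
- The silyl triflate may attack the MOM acetals.
- Silylation at the crowded carbon between two oxygen substituents may be slow.

The fallback sets out from phenol 7 and comes back at triflate 14, bypassing steps 5 to 7. Phenol 7 is iodinated once at one of its two equivalent ortho carbons under phenoxide conditions (I2, NaHCO3, THF–H2O, 0 °C), which leave a trisubstituted alkene alone. This gives 2-iodo-3,5-bis(methoxymethoxy)-4-(3-methylbut-2-en-1-yl)phenol F4. Warming with (Me3Si)2NH gives the aryl trimethylsilyl ether F5. n-BuLi in THF at −78 °C then triggers iodine–lithium exchange, which is far faster than any C–H deprotonation, and gives the aryllithium F6. A retro-Brook 1,3-shift of silicon from O to C converts it into the lithium phenoxide F7, the lithium salt of 13, and Tf2O at −78 °C turns this into 14.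

**3. Step 8 (site-selective propargylation).**
- Discrimination between the two catechol hydroxyls may be incomplete.
- The catechol may sequester the copper catalyst.
- The tertiary chloride may eliminate before etherification.

The fallback sets out from aldehyde 15 and comes back at ether 18, replacing steps 8 and 9 by a temporary-protection sequence in which only one free phenol ever meets the tertiary chloride. Aldehyde 15 is allylated selectively at the acidic 4-OH (allyl bromide, NaHCO3, NaI (cat.), DMF, 40 °C) to give 4-(allyloxy)-3-hydroxybenzaldehyde F8. MOMCl and i-Pr2NEt give 4-(allyloxy)-3-(methoxymethoxy)benzaldehyde F9. Pd(PPh3)4 (cat.) with K2CO3 in MeOH cleaves the aryl allyl ether to 4-hydroxy-3-(methoxymethoxy)benzaldehyde F10. Etherification of F10 with 16 (K2CO3, KI (cat.), CuI (cat.), DMF, 60 °C) then gives 18.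

Further compounds
F1 | step 13 | N-methoxy-N-methyl-2-[8-(methoxymethoxy)-2,2-dimethyl-2H-chromen-6-yl]acetamide | CON(C)C(=O)Cc1cc(OCOC)c2OC(C)(C)C=Cc2c1
F2 | step 13 | 2-{2-[8-(methoxymethoxy)-2,2-dimethyl-2H-chromen-6-yl]acetyl}-3,5-bis(methoxymethoxy)-4-(3-methylbut-2-en-1-yl)phenyl N-(tert-butyldimethylsilyl)-N-(propan-2-yl)carbamate | CC(C)=CCc1c(OCOC)cc(OC(=O)N(C(C)C)[Si](C)(C)C(C)(C)C)c(C(=O)Cc2cc(OCOC)c3OC(C)(C)C=Cc3c2)c1OCOC
F3 | step 13 | 2-{2-[8-(methoxymethoxy)-2,2-dimethyl-2H-chromen-6-yl]acetyl}-3,5-bis(methoxymethoxy)-4-(3-methylbut-2-en-1-yl)phenyl N-(propan-2-yl)carbamate | CC(C)=CCc1c(OCOC)cc(OC(=O)NC(C)C)c(C(=O)Cc2cc(OCOC)c3OC(C)(C)C=Cc3c2)c1OCOC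
F4 | step 6 | 2-iodo-3,5-bis(methoxymethoxy)-4-(3-methylbut-2-en-1-yl)phenol | CC(C)=CCc1c(OCOC)cc(O)c(I)c1OCOC
F5 | step 6 | [2-iodo-3,5-bis(methoxymethoxy)-4-(3-methylbut-2-en-1-yl)phenoxy]trimethylsilane | CC(C)=CCc1c(OCOC)cc(O[Si](C)(C)C)c(I)c1OCOC
F6 | step 6 | 2,4-bis(methoxymethoxy)-3-(3-methylbut-2-en-1-yl)-6-(trimethylsilyloxy)phenyllithium | CC(C)=CCc1c(OCOC)cc(O[Si](C)(C)C)c([Li])c1OCOC
F7 | step 6 | lithium 3,5-bis(methoxymethoxy)-4-(3-methylbut-2-en-1-yl)-2-(trimethylsilyl)phenoxide | CC(C)=CCc1c(OCOC)cc(O[Li])c([Si](C)(C)C)c1OCOC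
F8 | step 8 | 4-(allyloxy)-3-hydroxybenzaldehyde | O=Cc1ccc(OCC=C)c(O)c1
F9 | step 8 | 4-(allyloxy)-3-(methoxymethoxy)benzaldehyde | O=Cc1ccc(OCC=C)c(OCOC)c1
F10 | step 8 | 4-hydroxy-3-(methoxymethoxy)benzaldehyde | O=Cc1ccc(O)c(OCOC)c1
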